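A direct plan would cut C9–C10 and build two ten-carbon halves: a ring-A γ-lactone taken on to the cesium oxalate A1 of its C10 carbinol, and an enone ester A2 from an intramolecular oxidopyrylium [5+2] cycloaddition.
A photoredox Giese reaction would join them to A3. δ-Lactonisation, SmI2 opening of the oxygen bridge to the cycloheptanone A4, a transannular C8–C14 alkylation and dehydration at C17 would finish the synthesis.
The weakest step would be the radical union. It would have to make the most hindered bond of the molecule (quaternary C10 to C9, beside the future quaternary C8) when both halves are most precious, and C9 and C10 would rest on two unrelated facial preferences.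
Next would be the SmI2 cleavage of the α-C–O bond. It would have to spare a primary bromide and an enolisable β-keto lactone in the same molecule, four steps from the end.
Third would be the run-up to A1. It would spend eight steps, mostly one-carbon and redox adjustments, on one ring and on a C10 centre that is then erased to a radical.

**Plan of the new route**
Feature used: C10 of ring A carries two one-carbon branches (C9, C20), and C6, C19 and C20 all lie on one face of ring A. C10 can therefore be carried as a prochiral C(CH2OH)2 carbon, and C9–C10–C20 is bought as protected dihydroxyacetone.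
Cuts: C3–C4 and C5–C10 (Diels–Alder; citraconic anhydride = C4, C5, C6, C18, C19); C8=C9 (Knoevenagel; acetoacetate = C7, C8, C15, C16); C8–C14 and C9–C11 (Diels–Alder; butadiene = C11–C14); C13–C16 (radical closure); C16=C17 (methylenation).
Ring order: ring A forms together with a provisional C6–O–C20 γ-lactone. The true γ-lactone (C19–O–C6) and the δ-lactone (C20–O–C7) then form together by a lactone relay. Ring C follows, and ring D is last.
The C9–C10 bond is never made, so there is no late union of two fragments. C10 is fixed by which CH2OH can reach C6, C8/C9 by one suprafacial addition anti to the C5 arm, and 11-OH by hydride attack on the convex face before ring D exists. No SmI2 step and no ether opening occur.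

Key step: step 3

Labels and assumption: atom labels follow ent-kaurane numbering of the target (ring A = C1–C5, C10; C18 = CH3). Step 5 is written for the amine enantiomer whose salt with the wanted acid proves the less soluble one.

Step 1
Reactants: 1, 2,2-dimethyl-1,3-dioxan-5-one; 2, allyltriphenylphosphonium bromide
Product: 3, 2,2-dimethyl-5-(prop-2-en-1-ylidene)-1,3-dioxane
Conditions: 2, n-BuLi, THF, −78 to 0 °C; then 1, −78 °C to rt
Reagents that add atoms: none
Why: Wittig olefination of a symmetrical ketone with the semi-stabilised allyl ylide should give the diene C10=C1–C2=C3 with C9 and C20 in place and no alkene geometry to control.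

Step 2
Reactants: 3, 2,2-dimethyl-5-(prop-2-en-1-ylidene)-1,3-dioxane
Product: 4, 2-(prop-2-en-1-ylidene)propane-1,3-diol
Conditions: PPTS (cat.), MeOH, rt
Reagents that add atoms: none
Why: Mild transacetalisation should free both hydroxymethyl groups without ionising the allylic C–O bonds.

Step 3
Reactants: 4, 2-(prop-2-en-1-ylidene)propane-1,3-diol; 5, citraconic anhydride
Product: 7, (±)-3a-(hydroxymethyl)-7-methyl-1-oxo-1,3,3a,6,7,7a-hexahydro-2-benzofuran-7-carboxylic acid (ring A cyclohexene cis-fused to the C6–O–C20 γ-lactone), via dienyl hydrogen citraconate 6 (not isolated)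
Conditions: PhMe, 80 °C; then o-xylene (0.02 M), BHT, 140 °C
Reagents that add atoms: none
Why: The less hindered carbonyl of 5 (next to =CH) acylates one CH2OH of 4, and the dienyl hydrogen citraconate 6 undergoes a thermal type-1 intramolecular [4+2] cycloaddition through its three-atom ester tether (closest known type: intramolecular Diels–Alder reactions of 2,4-dienyl citraconates and maleates). Ring A closes through the two new σ-bonds C5–C10 and C3–C4, and the five-membered C6–O–C20 lactone is the tether ring, fused at C5–C10. C4 and C5 are set relative to each other by suprafacial addition to the (Z)-alkene, which puts C19 and C6 cis and C18 trans to them. C10 is not set by the transition state, because both of its branches are CH2OH: it becomes stereogenic only through the lactone, and only the branch cis to C6 can hold a cis-fused γ-lactone, so that branch is defined as C20 and the free one, trans to C6, as C9. Therefore E and Z tether isomers, endo and exo modes, the intermolecular pathway through free 5 (its half-esters revert on heating) and any trans-fused product (by translactonisation) should all converge on 7. The one selectivity needed is regiochemical (C10 to C5, not to C4), and it is secured by the tether on C6 and by the penalty for joining two fully substituted carbons; 7 is racemic and is resolved in step 5.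

Step 4
Reactants: 7, (±)-cyclohexene lactone acid
Product: 8, (±)-3a-(hydroxymethyl)-7-methyl-1-oxooctahydro-2-benzofuran-7-carboxylic acid
Conditions: H2 (1 atm), 10% Pd/C, EtOAc, rt
Reagents that add atoms: none
Why: Catalytic hydrogenation of the only C=C gives C1H2–C2H2 and creates no stereocentre.

Step 5
Reactants: 8, (±)-saturated lactone acid; 9, 1-phenylethylamine (0.5 equiv, the enantiomer that crystallises with the wanted acid)
Product: 10, 1-phenylethylammonium salt of the enantiomer of 8 that has the target configuration at C4, C5 and C10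
Conditions: EtOAc/i-PrOH, 60 °C to rt; recrystallisation to constant rotation
Reagents that add atoms: none
Why: Classical resolution of a crystalline carboxylic acid through its diastereomeric salt sets the absolute configuration at a stage where only two inexpensive components have been invested.

Step 6
Reactants: 10, resolved ammonium salt
Product: 12, 3a-formyl-7-methyl-1-oxooctahydro-2-benzofuran-7-carboxylic acid (C9 aldehyde, C19 acid, C6–O–C20 lactone), via the free resolved hydroxy acid 11 (not isolated)
Conditions: 1 M HCl/EtOAc; then Dess–Martin periodinane, CH2Cl2, 0 °C to rt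
Reagents that add atoms: none
Why: Dess–Martin oxidation acts on the only free alcohol, because C20–O is masked in the lactone, and the aldehyde is α-quaternary and cannot epimerise.

Step 7
Reactants: 12, aldehyde acid
Product: 13, 3a-(1,3-dioxolan-2-yl)-7-methyl-1-oxooctahydro-2-benzofuran-7-carboxylic acid
Conditions: (TMSOCH2)2, TMSOTf (5 mol %), CH2Cl2, −78 to −20 °C; aq NaH2PO4
Reagents that add atoms: 1,2-bis(trimethylsilyloxy)ethane, C[Si](C)(C)OCCO[Si](C)(C)C
Why: Noyori acetalisation masks the neopentyl aldehyde under aprotic conditions that do not esterify the hindered acid.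

Step 8
Reactants: 13, dioxolane acid
Product: 14, 3a-(1,3-dioxolan-2-yl)-7-(hydroxymethyl)-7-methyloctahydro-2-benzofuran-1-one (C19-OH free)
Conditions: BH3·SMe2, THF, 0 °C to rt; MeOH
Reagents that add atoms: none
Why: Borane reduces a carboxylic acid much faster than a lactone or an acetal and so brings C19 to the alcohol level.

Step 9
Reactants: 14, dioxolane alcohol; 15, methyl acetoacetate
Product: 19, spiro bis-lactone (3-acetyl-5,6-dihydro-2H-pyran-2-one spiro-fused at C10 to ring A), via hydroxy aldehyde 16 (not isolated), via Knoevenagel adduct 17 (not isolated), via lactone isomer 18 (not isolated)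
Conditions: (i) 1 M HCl, THF, 40 °C, crude taken on; (ii) 15, piperidine/AcOH (20 mol % each), PhMe, reflux, Dean–Stark; (iii) CSA (10 mol %), 4 Å MS, PhMe, reflux
Reagents that add atoms: none
Why: Acetal hydrolysis frees the C9 aldehyde (16: C6–O–C20 lactone kept, C19-OH free), the Knoevenagel condensation to the methyl 2-acetylacrylate 17 runs while C20–O is still acylated (so no retro-aldol loss of formaldehyde), and in the acid-catalysed lactone relay C19-OH takes over C6 (18) and the released C20-OH captures the C7 ester; E/Z and lactone isomers interconvert, and only the isomer with C7 cis to C10 and C20-OH free can close, irreversibly by loss of MeOH.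

Step 10
Reactants: 19, spiro acyl-dihydropyranone; 20, buta-1,3-diene
Product: 21, Diels–Alder adduct: cyclohexene ring C (C12=C13) cis-fused to the δ-lactone at C8–C9, with acetyl (C15, C16) on quaternary C8; C14 and C11 on one face, C15 and H-9 on the other
Conditions: ZnCl2 (2 equiv), 20 (excess), CH2Cl2, sealed tube, rt to 40 °C
Reagents that add atoms: none
Why: In this Lewis-acid Diels–Alder reaction of a doubly activated 3-acyl-5,6-dihydropyran-2-one (compare 2-acyl-4,4-dialkylcyclohexenones), suprafacial addition makes C8–C14 and C9–C11 cis, and the diene should approach from the C1H2 side of spiro C10, anti to the branched C5 arm, which sets C8 and C9 relative to C10.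

Step 11
Reactants: 21, Diels–Alder adduct
Product: 22, the C11 enone of 21 (C11=O, C12=C13)
Conditions: Rh2(cap)4 (1 mol %), aq t-BuOOH (5 equiv), DCE, 40 °C
Reagents that add atoms: tert-butyl hydroperoxide, CC(C)(C)OO
Why: Allylic C–H oxidation should occur at C11 rather than at C14, which is neopentyl and deactivated by the two carbonyls on C8, and the non-basic medium leaves the now acidic H-9 untouched.

Step 12
Reactants: 22, enone
Product: 23, the 11-allylic alcohol of 22 (11-OH cis to C10 and C7)
Conditions: NaBH4, CeCl3·7H2O, MeOH/CH2Cl2, −78 °C; AcOH quench at −78 °C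
Reagents that add atoms: none
Why: In the Luche 1,2-reduction hydride should arrive on the convex face that carries H-9 and C15, because C10 and C7 cover the other face, which places 11-OH cis to C10; the hindered C15 ketone survives, and the cold acidic quench keeps the alkoxide from attacking C7.

Step 13
Reactants: 23, allylic alcohol
Product: 25, the 11-O-triethylsilyl C16 bromo ketone (C8–C(=O)CH2Br), via the 11-O-TES C15 triethylsilyl enol ether 24 (not isolated)
Conditions: TESOTf (2.3 equiv), Et3N, CH2Cl2, −78 to 0 °C; then NBS, THF, −78 °C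
Reagents that add atoms: triethylsilyl triflate, CC[Si](CC)(CC)OS(=O)(=O)C(F)(F)F; N-bromosuccinimide, O=C1CCC(=O)N1Br
Why: Silylation of 11-OH and soft enolisation at C16, the only enolisable position of the ketone, are followed by bromination of the silyl enol ether, which is far more nucleophilic than the ring alkene.

Step 14
Reactants: 25, bromo ketone
Product: 26, 11-O-TES 17-nor tetracycle (bicyclo[3.2.1]octane with C15 ketone and C16H2; both lactones in place)
Conditions: Bu3SnH (syringe pump), AIBN, PhH (5 mM), 80 °C
Reagents that add atoms: none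
Why: In this reductive 5-exo-trig radical cyclisation the electrophilic C16 radical, on the arm axial at C8, adds to C13 (the alkene carbon remote from the C11–O dipole) to close ring D; the bridge can span only one face, so C8 dictates C13, and 6-endo closure would force ring C into a boat.

Step 15
Reactants: 26, 17-nor ketone
Product: 28, ludongnin A, via 11-O-triethylsilyl ludongnin A 27 (not isolated)
Conditions: (CH2O)n, i-Pr2NH·CF3CO2H, THF, reflux; then 1 M HCl, THF, rt
Reagents that add atoms: formaldehyde (as paraformaldehyde), C=O
Why: Mannich-type α-methylenation can occur only at C16 because C8 is quaternary, and mild acid then removes the TES group without touching the enone or the lactones.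

**Compound list**
1 | 2,2-dimethyl-1,3-dioxan-5-one | CC1(C)OCC(=O)CO1 | starting material
2 | allyltriphenylphosphonium bromide | C=CC[P+](c1ccccc1)(c1ccccc1)c1ccccc1.[Br-] | starting material
3 | 2,2-dimethyl-5-(prop-2-en-1-ylidene)-1,3-dioxane | C=CC=C1COC(C)(C)OC1 | intermediate
4 | 2-(prop-2-en-1-ylidene)propane-1,3-diol | C=CC=C(CO)CO | intermediate
5 | citraconic anhydride | CC1=CC(=O)OC1=O | starting material
6 | dienyl hydrogen citraconate, (Z)-4-{[2-(hydroxymethyl)penta-2,4-dien-1-yl]oxy}-2-methyl-4-oxobut-2-enoic acid (C6 half-ester; E/Z at C10=C1) | OC(=O)/C(C)=C\C(=O)OCC(CO)=CC=C | intermediate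
7 | (±)-cyclohexene lactone acid (C1=C2; cis-fused C6–O–C20 γ-lactone; C6, C19 (CO2H) and C20 on one face of ring A, C9H2OH, C18 and H-5 on the other; racemate, wanted enantiomer drawn) | OC[C@]12C=CC[C@@](C)(C(=O)O)[C@H]1C(=O)OC2 | intermediate
8 | (±)-saturated lactone acid (racemate, wanted enantiomer drawn) | OC[C@]12CCC[C@@](C)(C(=O)O)[C@H]1C(=O)OC2 | intermediate
9 | 1-phenylethylamine (single enantiomer; configuration of the amine not encoded in the SMILES of 9 or 10) | CC(N)c1ccccc1 | starting material
10 | 1-phenylethylammonium salt of the resolved acid | OC[C@]12CCC[C@@](C)(C(=O)[O-])[C@H]1C(=O)OC2.CC([NH3+])c1ccccc1 | intermediate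
11 | resolved hydroxy lactone acid (single enantiomer) | OC[C@]12CCC[C@@](C)(C(=O)O)[C@H]1C(=O)OC2 | intermediate
12 | C9 aldehyde, C19 acid, C6–O–C20 lactone | O=C[C@]12CCC[C@@](C)(C(=O)O)[C@H]1C(=O)OC2 | intermediate
13 | C9 dioxolane, C19 acid | O1CCOC1[C@]23CCC[C@@](C)(C(=O)O)[C@H]2C(=O)OC3 | intermediate
14 | C9 dioxolane, C19 alcohol | O1CCOC1[C@]23CCC[C@@](C)(CO)[C@H]2C(=O)OC3 | intermediate
15 | methyl acetoacetate | CC(=O)CC(=O)OC | starting material
16 | hydroxy aldehyde: C9 aldehyde, C19 alcohol, C6–O–C20 lactone | O=C[C@]12CCC[C@@](C)(CO)[C@H]1C(=O)OC2 | intermediate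
17 | Knoevenagel adduct: methyl 2-acetyl-3-(C10)acrylate, C6–O–C20 lactone, free C19-OH (E/Z) | COC(=O)C(C(C)=O)=C[C@]12CCC[C@@](C)(CO)[C@H]1C(=O)OC2 | intermediate
18 | lactone isomer of 17: C19–O–C6 lactone, free C20-OH (E/Z) | COC(=O)C(C(C)=O)=C[C@@]1(CCC[C@@]2(C)COC(=O)[C@H]21)CO | intermediate
19 | spiro bis-lactone: 3-acetyl-5,6-dihydro-2H-pyran-2-one (O, C7, C8=C9, C10, C20) spiro at C10 to ring A, which carries the cis-fused C19–O–C6 γ-lactone | CC(=O)C1=C[C@@]2(CCC[C@@]3(C)COC(=O)[C@H]32)COC1=O | intermediate
20 | buta-1,3-diene | C=CC=C | starting material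
21 | Diels–Alder adduct (ring C, C12=C13) | CC(=O)[C@]12CC=CC[C@H]1[C@@]1(CCC[C@@]3(C)COC(=O)[C@H]31)COC2=O | intermediate
22 | C11 enone | CC(=O)[C@]12CC=CC(=O)[C@H]1[C@@]1(CCC[C@@]3(C)COC(=O)[C@H]31)COC2=O | intermediate
23 | 11-allylic alcohol | CC(=O)[C@]12CC=C[C@@H](O)[C@H]1[C@@]1(CCC[C@@]3(C)COC(=O)[C@H]31)COC2=O | intermediate
24 | 11-O-TES, C15 TES enol ether | C=C(O[Si](CC)(CC)CC)[C@]12CC=C[C@@H](O[Si](CC)(CC)CC)[C@H]1[C@@]1(CCC[C@@]3(C)COC(=O)[C@H]31)COC2=O | intermediate
25 | 11-O-TES C16 bromo ketone | BrCC(=O)[C@]12CC=C[C@@H](O[Si](CC)(CC)CC)[C@H]1[C@@]1(CCC[C@@]3(C)COC(=O)[C@H]31)COC2=O | intermediate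
26 | 11-O-TES 17-nor tetracycle | C1C(=O)[C@]23C[C@H]1C[C@@H](O[Si](CC)(CC)CC)[C@H]2[C@@]1(CCC[C@@]2(C)COC(=O)[C@H]21)COC3=O | intermediate
27 | 11-O-TES ludongnin A | C=C1C(=O)[C@]23C[C@H]1C[C@@H](O[Si](CC)(CC)CC)[C@H]2[C@@]1(CCC[C@@]2(C)COC(=O)[C@H]21)COC3=O | intermediate
28 | ludongnin A | C=C1C(=O)[C@]23C[C@H]1C[C@@H](O)[C@H]2[C@@]1(CCC[C@@]2(C)COC(=O)[C@H]21)COC3=O | target

Total step count: 15. Longest linear sequence: 15.

**Steps most likely to fail**

Step 3. The cycloaddition may be sluggish at the fully substituted diene terminus, and a [1,5]-hydrogen shift of the inside CH2O hydrogens or polymerisation may overtake it. The fallback runs from 5 back to 8 and does not make the quaternary carbon in the cycloaddition. (E)-Penta-2,4-dienal and triethyl orthoformate would give (E)-5,5-diethoxypenta-1,3-diene F1. Its monosubstituted terminus should add 5 intermolecularly (PhMe, 110 °C) to give the all-cis anhydride acetal F2. Hydrogenation would give the saturated anhydride acetal F3, and aqueous acid the aldehyde diacid F4. A Tollens sequence (aq CH2O, NaOH: aldol at C10, then crossed Cannizzaro reduction) would give the bis(hydroxymethyl) diacid F5. On acidification F5 should lactonise through the CH2OH cis to C6 to give racemic 8.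

Step 9. Three things may go wrong:
- Condensation at the neopentyl aldehyde may be slow.
- Premature lactone migration may expose a β-hydroxy aldehyde to retro-aldol cleavage.
- The lactone relay may stall before the δ-lactone closes.

The fallback runs from 12 back to 19. It olefinates while C19 is still the acid and adds the acetyl group only after the ring is made. A Z-selective Ando olefination (methyl (diphenoxyphosphoryl)acetate, NaH) would give the (Z)-enoate acid F6. Borane would reduce the acid to the (Z)-enoate alcohol F7. CSA in hot toluene would run the relay to the unsubstituted spiro 5,6-dihydropyran-2-one bis-lactone F8. I2/pyridine would give the 3-iodo lactone F9. Stille coupling with tributyl(1-ethoxyvinyl)stannane would give the ethoxyvinyl lactone F10, and dilute acid would convert F10 into 19.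

Step 14. The radical may close in the 6-endo mode to a bicyclo[2.2.2]octane, or it may be reduced before it cyclises. The fallback runs from 23 back to 26 and replaces the radical closure by an ionic, stereospecific one. Hydroxyl-directed epoxidation (VO(acac)2, t-BuOOH) would give the 12,13-epoxy alcohol F11, with the epoxide on the face of 11-OH. TESOTf/2,6-lutidine would give its TES ether F12. LiHMDS would form the C16 enolate, which should open the epoxide at C13 from the opposite face (5-exo-tet) to give the 12-hydroxy tetracycle F13. 1,1'-Thiocarbonyldiimidazole would give the imidazolylthiocarbonyl derivative F14, and Barton–McCombie reduction (Bu3SnH, AIBN) would give 26.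

**Further compounds**
F1 | step 3 | (E)-5,5-diethoxypenta-1,3-diene | C=C/C=C/C(OCC)OCC
F2 | step 3 | (±)-all-cis Diels–Alder anhydride acetal (C1=C2) | CCOC(OCC)[C@H]1C=CC[C@@]2(C)C(=O)OC(=O)[C@@H]12
F3 | step 3 | (±)-saturated anhydride acetal | CCOC(OCC)[C@H]1CCC[C@@]2(C)C(=O)OC(=O)[C@@H]12
F4 | step 3 | (±)-aldehyde diacid | O=C[C@H]1CCC[C@@](C)(C(=O)O)[C@H]1C(=O)O
F5 | step 3 | (±)-bis(hydroxymethyl) diacid | OCC1(CO)CCC[C@@](C)(C(=O)O)[C@H]1C(=O)O
F6 | step 9 | (Z)-enoate acid, C6–O–C20 lactone | COC(=O)/C=C\[C@]12CCC[C@@](C)(C(=O)O)[C@H]1C(=O)OC2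
F7 | step 9 | (Z)-enoate alcohol, C6–O–C20 lactone | COC(=O)/C=C\[C@]12CCC[C@@](C)(CO)[C@H]1C(=O)OC2
F8 | step 9 | spiro 5,6-dihydropyran-2-one bis-lactone | O=C1C=C[C@@]2(CCC[C@@]3(C)COC(=O)[C@H]32)CO1
F9 | step 9 | 3-iodo spiro bis-lactone | O=C1C(I)=C[C@@]2(CCC[C@@]3(C)COC(=O)[C@H]32)CO1
F10 | step 9 | 3-(1-ethoxyvinyl) spiro bis-lactone | C=C(OCC)C1=C[C@@]2(CCC[C@@]3(C)COC(=O)[C@H]32)COC1=O
F11 | step 14 | 12,13-epoxy 11-alcohol | CC(=O)[C@]12C[C@H]3O[C@H]3[C@@H](O)[C@H]1[C@@]1(CCC[C@@]3(C)COC(=O)[C@H]31)COC2=O
F12 | step 14 | 12,13-epoxy 11-O-TES ether | CC(=O)[C@]12C[C@H]3O[C@H]3[C@@H](O[Si](CC)(CC)CC)[C@H]1[C@@]1(CCC[C@@]3(C)COC(=O)[C@H]31)COC2=O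
F13 | step 14 | 12-hydroxy 11-O-TES 17-nor tetracycle | C1C(=O)[C@]23C[C@H]1[C@@H](O)[C@@H](O[Si](CC)(CC)CC)[C@H]2[C@@]1(CCC[C@@]2(C)COC(=O)[C@H]21)COC3=O
F14 | step 14 | 12-O-(imidazol-1-ylthiocarbonyl) derivative of F13 | C1C(=O)[C@]23C[C@H]1[C@@H](OC(=S)n4ccnc4)[C@@H](O[Si](CC)(CC)CC)[C@H]2[C@@]1(CCC[C@@]2(C)COC(=O)[C@H]21)COC3=O
A1 | direct plan | cesium oxalate of the ring-A C10 carbinol (γ-lactone, C20 acetate) | [Cs+].[O-]C(=O)C(=O)OC1(COC(C)=O)CCC[C@@]2(C)COC(=O)[C@H]21
A2 | direct plan | 8-oxabicyclo[3.2.1]octenone methyl ester with C14 bromide and C17 OTBS | O=C1C(C(=O)OC)=C[C@H]2C[C@H](CBr)[C@]1(CO[Si](C)(C)C(C)(C)C)O2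
A3 | direct plan | Giese adduct (C9–C10 bond) | O=C1C(C(=O)OC)[C@H]([C@]3(COC(C)=O)CCC[C@@]5(C)COC(=O)[C@H]53)[C@H]2C[C@H](CBr)[C@]1(CO[Si](C)(C)C(C)(C)C)O2
A4 | direct plan | cycloheptanone β-keto lactone with 11-OH and C14 bromide | O=C1C2C(=O)OC[C@]3(CCC[C@@]4(C)COC(=O)[C@H]43)[C@@H]2[C@H](O)C[C@H](CBr)C1CO[Si](C)(C)C(C)(C)C
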